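**Plan**

- Retrosynthesis: the two ester C–O bonds (angelate at O9, tiglate at O8) are cut first, then C7–C11 (acetone aldol), then C9–C10 of ring B (intramolecular Michael addition), and last C5–C6 together with a temporary C2–C7 bond (Diels–Alder, undone by retro-aldol).
- Feature used: C5 is quaternary, sits γ to the ring A carbonyl C2 across C1=C10 and carries C6 trans to the C4 methyl. The C2 oxygen can hold a temporary C2–C7 bond, so ring A as its 1-silyloxy-1,3-diene (C2, C1, C10, C5) can add a vinyl ketone across C5 and C2.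
- Forward: ring A comes from 4-methylphenol as dienol ether 8. The [4+2] with a vinyl ketone that already carries the C9 oxygen as a spectator PMB ether gives bicyclo[2.2.2]octene 14. Fluoride retro-aldol and Michael closure then form the cis-fused ring B, after which C7, C8 and C9 are adjusted and the esters attached.
- Stereochemistry: C4 from a catalytic enantioselective conjugate methylation; C5 from the diene face opposite the C4 methyl; C10 from the tether (cis fusion); C7 from an equatorial aldol; C8 and C9 from hydride delivery to the convex β face of ring B.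

Key step: step 7

Remark: eremophilane numbering is used, β is the face carrying the C4 and C5 methyl groups, and the target is taken as drawn, (4S,5R,7R,8R,9S,10S) with the Z ester on O9 and the E ester on O8.

**Route**

Step 1
Reactants: 1 4-methylphenol; 2 methanol
Product: 3 4-methoxy-4-methylcyclohexa-2,5-dien-1-one
Conditions: PhI(OAc)2, MeOH, 0 °C
Reagents that add atoms: methanol (2), CO
Why: Oxidative dearomatisation of a para-alkylphenol with an aryliodine diacetate in methanol traps the phenoxenium ion at C4 and should give the achiral, prochiral para-quinol methyl ether.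

Step 2
Reactants: 3 4-methoxy-4-methylcyclohexa-2,5-dien-1-one; 4 dimethylzinc
Product: 5 (5S)-4-methoxy-4,5-dimethylcyclohex-2-en-1-one (both C4 epimers, carried on together)
Conditions: Me2Zn, Cu(OTf)2 (cat.), (R)-1,1'-binaphthalene-2,2'-diyl N,N-bis[(S)-1-phenylethyl]phosphoramidite (cat.; the ligand antipode that places the new centre S, expected by analogy with cyclohexenone), toluene, −25 °C; aq. NH4Cl
Reagents that add atoms: dimethylzinc (4), C[Zn]C
Why: Copper-catalysed enantioselective conjugate addition desymmetrises the dienone, the chiral copper–phosphoramidite complex choosing one of the two enantiotopic β-carbons so that the methyl-bearing centre (the future C4) should be S whichever way the methoxy group points, and the zinc enolate formed is protected from a second addition.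

Step 3
Reactants: 5 (5S)-4-methoxy-4,5-dimethylcyclohex-2-en-1-one
Product: 6 (5S)-4,5-dimethylcyclohex-3-en-1-one
Conditions: SmI2, THF, MeOH, −78 °C
Reagents that add atoms: none
Why: Two-electron reduction of the enone by SmI2 should expel the γ-methoxide (reductive cleavage of a vinylogous α-alkoxy ketone), and kinetic α-protonation of the dienolate leaves the β,γ-unsaturated ketone; the methyl-bearing stereocentre is untouched while the former C–OMe carbon becomes planar.

Step 4
Reactants: 6 (5S)-4,5-dimethylcyclohex-3-en-1-one; 7 tert-butyldimethylsilyl trifluoromethanesulfonate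
Product: 8 tert-butyl{[(5S)-4,5-dimethylcyclohexa-1,3-dien-1-yl]oxy}dimethylsilane
Conditions: TBSOTf, Et3N, CH2Cl2, 0 °C
Reagents that add atoms: tert-butyldimethylsilyl trifluoromethanesulfonate (7), CC(C)(C)[Si](C)(C)OS(=O)(=O)C(F)(F)F
Why: Soft enolisation (O-silylation, then deprotonation by the amine) removes the doubly activated proton between the carbonyl and the C=C bond and should give only the linear 1-silyloxy-1,3-diene, with the allylic stereocentre unaffected.

Step 5
Reactants: 9 2-chloro-N-methoxy-N-methylacetamide; 10 (4-methoxyphenyl)methanol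
Product: 11 N-methoxy-2-[(4-methoxybenzyl)oxy]-N-methylacetamide
Conditions: NaH, THF, 0 °C to rt
Reagents that add atoms: (4-methoxyphenyl)methanol (10), COc1ccc(CO)cc1
Why: Williamson ether synthesis: the sodium alkoxide displaces the activated α-chloride of the amide by SN2.

Step 6
Reactants: 11 N-methoxy-2-[(4-methoxybenzyl)oxy]-N-methylacetamide; 12 vinylmagnesium bromide
Product: 13 1-[(4-methoxybenzyl)oxy]but-3-en-2-one
Conditions: vinylmagnesium bromide, THF, −20 °C; inverse quench into cold 1 M HCl
Reagents that add atoms: vinylmagnesium bromide (12), C=C[Mg]Br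
Why: Weinreb ketone synthesis: the chelated tetrahedral intermediate stops at mono-addition, and the acidic inverse quench keeps the liberated amine from adding to the vinyl ketone.

Step 7
Reactants: 8 tert-butyl{[(5S)-4,5-dimethylcyclohexa-1,3-dien-1-yl]oxy}dimethylsilane; 13 1-[(4-methoxybenzyl)oxy]but-3-en-2-one
Product: 14 1-[(1R,2S,4R,8S)-1-(tert-butyldimethylsilyloxy)-4,8-dimethylbicyclo[2.2.2]oct-5-en-2-yl]-2-[(4-methoxybenzyl)oxy]ethan-1-one (endo adduct)
Conditions: toluene, 70 °C, BHT (cat.), sealed tube
Reagents that add atoms: none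
Why: A thermal normal-electron-demand [4+2] cycloaddition (the Diels–Alder reaction of a 1-silyloxycyclohexa-1,3-diene with a vinyl ketone is the closest known reaction type) joins C5 to C6 and C2 to C7 suprafacially in one concerted step. The new six-membered carbocycle C2–C7–C6–C5–C10–C1 closes by this cycloaddition and, being bridged by C3–C4, forms the bicyclo[2.2.2]oct-5-ene. Regiochemistry follows from the silyloxy group: the largest HOMO coefficient lies on the remote diene terminus C5, which bonds to the unsubstituted β-carbon C6 of the enone, so the acyl-bearing C7 ends up next to the oxygenated bridgehead C2. C5 is set by approach of the dienophile to the diene face opposite the methyl group on the neighbouring sp3 carbon C4, which places C6 trans and the C5 methyl cis to the C4 methyl, and bridgehead C2 is tied to C5 by the suprafacial addition. C7 is set by the endo rule, but this centre is erased when the C2–C7 bond is cleaved in step 8. The step therefore needs only facial and regiochemical selectivity, secured by the single C4 stereocentre and by the C2 silyloxy group, and the moderate temperature keeps the diene from [1,5]-hydrogen shifts.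

Step 8
Reactants: 14 endo adduct
Product: 17 cis-fused 9β-(4-methoxybenzyloxy)-4β,5β-dimethyl-10βH-decalin-2,8-dione, via bridgehead alkoxide 15 (not isolated), via enone 16 (not isolated)
Conditions: TBAF, THF, 0 °C to rt; then t-BuOK (cat.), t-BuOH, rt; aq. NH4Cl
Reagents that add atoms: none
Why: Fluoride frees the bridgehead alkoxide, whose retro-aldol fragmentation (driven by loss of bicyclic strain and formation of the conjugated C2 enone) cuts the temporary C2–C7 bond, and the alkoxy-ketone enolate at C9 then closes ring B by a 6-(enolendo)-exo-trig intramolecular Michael addition to C10; the three-atom tether from C5 can reach only the face of C10 on which C6 stands, which makes the fusion cis (C10–H β), and C9 should settle with its ether equatorial (β) through a chair transition state of the Z-enolate and because it stays epimerisable.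

Step 9
Reactants: 17 cis-fused dione; 18 ethane-1,2-diol
Product: 19 2,2-(ethylenedioxy)-9β-(4-methoxybenzyloxy)-4β,5β-dimethyl-10βH-decalin-8-one
Conditions: ethane-1,2-diol (1.2 equiv), PPTS (cat.), benzene, reflux, Dean–Stark trap
Reagents that add atoms: ethane-1,2-diol (18), OCCO
Why: Acid-catalysed ketalisation should distinguish the two ketones because the C8 carbonyl is deactivated by its α-alkoxy substituent (destabilised oxocarbenium ion) and flanked by the substituted C9, so that only the C2 ketone forms the dioxolane; no stereocentre is formed.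

Step 10
Reactants: 19 C2 ketal ketone; 20 acetone
Product: 21 2,2-(ethylenedioxy)-7β-(2-hydroxypropan-2-yl)-9β-(4-methoxybenzyloxy)-4β,5β-dimethyl-10βH-decalin-8-one
Conditions: LDA, THF, −78 °C; acetone, −78 °C; AcOH, −78 °C
Reagents that add atoms: acetone (20), CC(C)=O
Why: Kinetic deprotonation removes a proton from the C7 methylene and not from the oxygen-bearing C9 methine, and the aldol addition of the lithium enolate to acetone should place the new group equatorial on the convex β face, the all-equatorial 7β,9β arrangement also being the thermodynamic one; the cold acidic quench prevents retro-aldol.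

Step 11
Reactants: 21 aldol adduct
Product: 22 2,2-(ethylenedioxy)-7β-(2-hydroxypropan-2-yl)-9β-(4-methoxybenzyloxy)-4β,5β-dimethyl-10βH-decalin-8α-ol
Conditions: Me4NBH(OAc)3, MeCN/AcOH, −25 °C
Reagents that add atoms: none
Why: Hydroxyl-directed reduction (Evans–Saksena type): the tertiary hydroxyl exchanges onto boron and delivers hydride intramolecularly to the β (axial) face of the C8 carbonyl, which should give the equatorial 8α-alcohol trans to the C7 side chain.

Step 12
Reactants: 22 diol; 23 (E)-2-methylbut-2-enoyl chloride (tigloyl chloride)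
Product: 24 2,2-(ethylenedioxy)-7β-(2-hydroxypropan-2-yl)-9β-(4-methoxybenzyloxy)-4β,5β-dimethyl-10βH-decalin-8α-yl (E)-2-methylbut-2-enoate
Conditions: tigloyl chloride, pyridine, DMAP (cat.), CH2Cl2, 0 °C to rt
Reagents that add atoms: (E)-2-methylbut-2-enoyl chloride (23), ClC(=O)/C(C)=C/C
Why: DMAP-catalysed acylation of the secondary C8 alcohol; the tertiary alcohol is too hindered to react, and pyridine in place of a trialkylamine avoids the vinylketene pathway, so the E ester is kept.

Step 13
Reactants: 24 tiglate
Product: 25 2,2-(ethylenedioxy)-9β-(4-methoxybenzyloxy)-4β,5β-dimethyl-7β-(prop-1-en-2-yl)-10βH-decalin-8α-yl (E)-2-methylbut-2-enoate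
Conditions: SOCl2, pyridine, CH2Cl2, −20 °C
Reagents that add atoms: none
Why: Dehydration of the tertiary alcohol through its chlorosulfite (E2 elimination) should take a proton from one of the two methyl groups and not the single hindered C7–H, because the alternative tetrasubstituted C7=C11 alkene would suffer allylic strain against the equatorial C8 ester.

Step 14
Reactants: 25 isopropenyl tiglate
Product: 26 2,2-(ethylenedioxy)-9β-hydroxy-4β,5β-dimethyl-7β-(prop-1-en-2-yl)-10βH-decalin-8α-yl (E)-2-methylbut-2-enoate
Conditions: DDQ, CH2Cl2/pH 7 phosphate buffer, 0 °C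
Reagents that add atoms: none
Why: Oxidative cleavage of the 4-methoxybenzyl ether by DDQ (hydride abstraction to the stabilised benzylic cation, then hydrolysis) should leave the ester, the alkene and the buffered ketal intact.

Step 15
Reactants: 26 9β-alcohol
Product: 27 2,2-(ethylenedioxy)-4β,5β-dimethyl-9-oxo-7β-(prop-1-en-2-yl)-10βH-decalin-8α-yl (E)-2-methylbut-2-enoate
Conditions: Dess–Martin periodinane, CH2Cl2, 0 °C to rt
Reagents that add atoms: none
Why: Dess–Martin oxidation converts the C9 alcohol into the ketone under neutral conditions, so the adjacent epimerisable centres C8 and C10 should keep their configuration while the C9 centre is erased on purpose.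

Step 16
Reactants: 27 C9 ketone
Product: 28 2,2-(ethylenedioxy)-9α-hydroxy-4β,5β-dimethyl-7β-(prop-1-en-2-yl)-10βH-decalin-8α-yl (E)-2-methylbut-2-enoate
Conditions: LiBH(s-Bu)3, THF, −78 °C; AcOH, −78 °C
Reagents that add atoms: none
Why: Ketone reduction with a bulky trialkylborohydride: in the ring B chair that keeps the C7 and C8 substituents equatorial the axial α trajectory to C9 is blocked by the syn-axial C5–C4 bond (ring A folded under ring B), so hydride should enter from the convex β face and give the axial 9α-alcohol cis to the C8 ester; at −78 °C with a cold acidic quench the tiglate should neither be reduced nor migrate.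

Step 17
Reactants: 28 9α-alcohol; 29 (Z)-2-methylbut-2-enoic acid (angelic acid)
Product: 30 2,2-(ethylenedioxy)-4β,5β-dimethyl-9α-[(Z)-2-methylbut-2-enoyloxy]-7β-(prop-1-en-2-yl)-10βH-decalin-8α-yl (E)-2-methylbut-2-enoate
Conditions: angelic acid, 2,4,6-trichlorobenzoyl chloride, Et3N, toluene, rt; then 28, DMAP, toluene, 60 °C
Reagents that add atoms: (Z)-2-methylbut-2-enoic acid (29), OC(=O)/C(C)=C\C
Why: Yamaguchi esterification: the mixed 2,4,6-trichlorobenzoic anhydride of angelic acid, activated by DMAP, acylates the hindered axial C9 hydroxyl under conditions known to keep the Z double bond from isomerising to the E ester.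

Step 18
Reactants: 30 bis-ester ketal; 31 water
Product: 32 (4S,5R,7R,8R,9S,10S)-9-[(Z)-2-methylbut-2-enoyloxy]-8-[(E)-2-methylbut-2-enoyloxy]eremophil-11-en-2-one (target, CNP0249036.3)
Conditions: PPTS, acetone/H2O, 40 °C
Reagents that add atoms: water (31), O
Why: Mild acid-catalysed hydrolysis of the dioxolane (acetal cleavage) releases the C2 ketone without touching the two enoate esters or the isopropenyl group, and no stereocentre is affected.

**Compound list**

1 | 4-methylphenol | Cc1ccc(O)cc1 | starting material
2 | methanol | CO | starting material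
3 | 4-methoxy-4-methylcyclohexa-2,5-dien-1-one | COC1(C)C=CC(=O)C=C1 | intermediate
4 | dimethylzinc | C[Zn]C | starting material
5 | (5S)-4-methoxy-4,5-dimethylcyclohex-2-en-1-one (C4 epimers) | COC1(C)C=CC(=O)C[C@@H]1C | intermediate
6 | (5S)-4,5-dimethylcyclohex-3-en-1-one | CC1=CCC(=O)C[C@@H]1C | intermediate
7 | tert-butyldimethylsilyl trifluoromethanesulfonate | CC(C)(C)[Si](C)(C)OS(=O)(=O)C(F)(F)F | starting material
8 | tert-butyl{[(5S)-4,5-dimethylcyclohexa-1,3-dien-1-yl]oxy}dimethylsilane | CC1=CC=C(O[Si](C)(C)C(C)(C)C)C[C@@H]1C | intermediate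
9 | 2-chloro-N-methoxy-N-methylacetamide | CON(C)C(=O)CCl | starting material
10 | (4-methoxyphenyl)methanol | COc1ccc(CO)cc1 | starting material
11 | N-methoxy-2-[(4-methoxybenzyl)oxy]-N-methylacetamide | COc1ccc(COCC(=O)N(C)OC)cc1 | intermediate
12 | vinylmagnesium bromide | C=C[Mg]Br | starting material
13 | 1-[(4-methoxybenzyl)oxy]but-3-en-2-one | COc1ccc(COCC(=O)C=C)cc1 | intermediate
14 | 1-[(1R,2S,4R,8S)-1-(tert-butyldimethylsilyloxy)-4,8-dimethylbicyclo[2.2.2]oct-5-en-2-yl]-2-[(4-methoxybenzyl)oxy]ethan-1-one | COc1ccc(COCC(=O)[C@H]2C[C@@]3(C)C=C[C@]2(O[Si](C)(C)C(C)(C)C)C[C@@H]3C)cc1 | intermediate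
15 | tetrabutylammonium salt of the desilylated bridgehead alkoxide of 14 | COc1ccc(COCC(=O)[C@H]2C[C@@]3(C)C=C[C@]2([O-])C[C@@H]3C)cc1.CCCC[N+](CCCC)(CCCC)CCCC | intermediate (not isolated)
16 | (4R,5S)-4-{4-[(4-methoxybenzyl)oxy]-3-oxobutyl}-4,5-dimethylcyclohex-2-en-1-one | O=C1C=C[C@](C)(CCC(=O)COCc2ccc(OC)cc2)[C@@H](C)C1 | intermediate (not isolated)
17 | cis-fused 9β-(4-methoxybenzyloxy)-4β,5β-dimethyl-10βH-decalin-2,8-dione | C1C[C@@]2(C)[C@H](CC(=O)C[C@@H]2C)[C@@H](OCc3ccc(OC)cc3)C1=O | intermediate
18 | ethane-1,2-diol | OCCO | starting material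
19 | 2,2-(ethylenedioxy)-9β-(4-methoxybenzyloxy)-4β,5β-dimethyl-10βH-decalin-8-one | C1C[C@@]2(C)[C@H](CC3(OCCO3)C[C@@H]2C)[C@@H](OCc4ccc(OC)cc4)C1=O | intermediate
20 | acetone | CC(C)=O | starting material
21 | 2,2-(ethylenedioxy)-7β-(2-hydroxypropan-2-yl)-9β-(4-methoxybenzyloxy)-4β,5β-dimethyl-10βH-decalin-8-one | CC(C)(O)[C@H]1C[C@@]2(C)[C@H](CC3(OCCO3)C[C@@H]2C)[C@@H](OCc4ccc(OC)cc4)C1=O | intermediate
22 | 2,2-(ethylenedioxy)-7β-(2-hydroxypropan-2-yl)-9β-(4-methoxybenzyloxy)-4β,5β-dimethyl-10βH-decalin-8α-ol | CC(C)(O)[C@H]1C[C@@]2(C)[C@H](CC3(OCCO3)C[C@@H]2C)[C@@H](OCc4ccc(OC)cc4)[C@@H]1O | intermediate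
23 | (E)-2-methylbut-2-enoyl chloride | ClC(=O)/C(C)=C/C | starting material
24 | 8α-tiglate of 22 | CC(C)(O)[C@H]1C[C@@]2(C)[C@H](CC3(OCCO3)C[C@@H]2C)[C@@H](OCc4ccc(OC)cc4)[C@@H]1OC(=O)/C(C)=C/C | intermediate
25 | 2,2-(ethylenedioxy)-9β-(4-methoxybenzyloxy)-4β,5β-dimethyl-7β-(prop-1-en-2-yl)-10βH-decalin-8α-yl (E)-2-methylbut-2-enoate | C=C(C)[C@H]1C[C@@]2(C)[C@H](CC3(OCCO3)C[C@@H]2C)[C@@H](OCc4ccc(OC)cc4)[C@@H]1OC(=O)/C(C)=C/C | intermediate
26 | 9β-hydroxy analogue of 25 (PMB removed) | C=C(C)[C@H]1C[C@@]2(C)[C@H](CC3(OCCO3)C[C@@H]2C)[C@@H](O)[C@@H]1OC(=O)/C(C)=C/C | intermediate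
27 | 9-oxo compound | C=C(C)[C@H]1C[C@@]2(C)[C@H](CC3(OCCO3)C[C@@H]2C)C(=O)[C@@H]1OC(=O)/C(C)=C/C | intermediate
28 | 9α-hydroxy compound | C=C(C)[C@H]1C[C@@]2(C)[C@H](CC3(OCCO3)C[C@@H]2C)[C@H](O)[C@@H]1OC(=O)/C(C)=C/C | intermediate
29 | (Z)-2-methylbut-2-enoic acid | OC(=O)/C(C)=C\C | starting material
30 | 9α-angelate 8α-tiglate C2 ethylene ketal | C=C(C)[C@H]1C[C@@]2(C)[C@H](CC3(OCCO3)C[C@@H]2C)[C@H](OC(=O)/C(C)=C\C)[C@@H]1OC(=O)/C(C)=C/C | intermediate
31 | water | O | starting material
32 | (4S,5R,7R,8R,9S,10S)-9-[(Z)-2-methylbut-2-enoyloxy]-8-[(E)-2-methylbut-2-enoyloxy]eremophil-11-en-2-one | C=C(C)[C@H]1C[C@@]2(C)[C@H](CC(=O)C[C@@H]2C)[C@H](OC(=O)/C(C)=C\C)[C@@H]1OC(=O)/C(C)=C/C | target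

**Step count**

Total: 18 steps. Longest linear sequence: 16 steps (steps 1–4 and 7–18); steps 5 and 6 form the two-step dienophile branch.

**Steps most likely to fail, with fallbacks**

Step 13. The elimination may lose regiocontrol: a proton taken from C7 instead of a methyl group would move the double bond into the ring-substituted position. The fallback sets out from 19 and returns at 25. The C7 lithium enolate of 19 (LDA, CeCl3, THF, −78 °C) is added to 1-(trimethylsilyl)propan-2-one to give the β-hydroxysilane ketone F1. Directed reduction with Me4NBH(OAc)3 as in step 11 should give the diol F2, and tigloyl chloride, pyridine and DMAP the tiglate F3. Acid-induced Peterson olefination (BF3·OEt2, CH2Cl2, −78 °C) then removes silicon and hydroxyl across C11–C12 only, which fixes the position of the double bond and delivers 25.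

Step 16. Hydride delivery may show poor facial selectivity, and the neighbouring tiglate may be reduced in conjugate fashion or migrate to O9. The fallback sets out from 26 and returns at 28 without passing through the ketone. The equatorial 9β-alcohol is converted into the triflate F4 (Tf2O, pyridine, CH2Cl2, −20 °C). Displacement with inversion by Bu4NNO2 in DMF (nitrite-mediated triflate inversion of the Lattrell–Dax type, which runs best with an equatorial ester on the neighbouring carbon) should give the nitrite ester F5, which is hydrolysed during aqueous work-up to 28.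

Step 17. Acylation of the hindered axial hydroxyl may be slow, and the activated Z acid may isomerise to the E acid under forcing conditions. The fallback sets out from 28 and returns at 30. Esterification with 2-[bis(2,2,2-trifluoroethoxy)phosphoryl]propanoic acid (DCC, DMAP, CH2Cl2) gives the phosphonate ester F6. Still–Gennari olefination with acetaldehyde (KN(SiMe3)2, 18-crown-6, THF, −78 °C) then builds the Z-2-methylbut-2-enoate in place and should give 30.

**Further compounds**

F1 | step 13 | 2,2-(ethylenedioxy)-7β-[2-hydroxy-1-(trimethylsilyl)propan-2-yl]-9β-(4-methoxybenzyloxy)-4β,5β-dimethyl-10βH-decalin-8-one (C11 epimers) | C[Si](C)(C)CC(C)(O)[C@H]1C[C@@]2(C)[C@H](CC3(OCCO3)C[C@@H]2C)[C@@H](OCc4ccc(OC)cc4)C1=O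
F2 | step 13 | 8α-alcohol from F1 | C[Si](C)(C)CC(C)(O)[C@H]1C[C@@]2(C)[C@H](CC3(OCCO3)C[C@@H]2C)[C@@H](OCc4ccc(OC)cc4)[C@@H]1O
F3 | step 13 | 8α-tiglate of F2 | C[Si](C)(C)CC(C)(O)[C@H]1C[C@@]2(C)[C@H](CC3(OCCO3)C[C@@H]2C)[C@@H](OCc4ccc(OC)cc4)[C@@H]1OC(=O)/C(C)=C/C
F4 | step 16 | 9β-trifluoromethanesulfonate of 26 | C=C(C)[C@H]1C[C@@]2(C)[C@H](CC3(OCCO3)C[C@@H]2C)[C@@H](OS(=O)(=O)C(F)(F)F)[C@@H]1OC(=O)/C(C)=C/C
F5 | step 16 | 9α-nitrite ester | C=C(C)[C@H]1C[C@@]2(C)[C@H](CC3(OCCO3)C[C@@H]2C)[C@H](ON=O)[C@@H]1OC(=O)/C(C)=C/C
F6 | step 17 | 9α-{2-[bis(2,2,2-trifluoroethoxy)phosphoryl]propanoate} of 28 | C=C(C)[C@H]1C[C@@]2(C)[C@H](CC3(OCCO3)C[C@@H]2C)[C@H](OC(=O)C(C)P(=O)(OCC(F)(F)F)OCC(F)(F)F)[C@@H]1OC(=O)/C(C)=C/C
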